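**Retrosynthetic overview**

1. Structural feature: in the target the cyclopentane (C1, C2, C3, C9, C10) is fused along C3–C9 to the cycloheptene (C3 to C9). The oxygenated C8 is bonded to fusion carbon C9, and the other fusion carbon C3 is quaternary, so the skeleton is a trans-decalin (ring A: C1, C2, C3, C8, C9, C10; ring B: C3 to C8) in which C3 has moved from C8 to C9.
2. Endgame: target ⇐ desilylation, C1 acetylation, acetonide removal ⇐ C8 aroyl ester ⇐ Luche reduction of the 6-methyl-6-en-8-one 20 ⇐ ketone 14 by two Saegusa–Ito dehydrogenations around a cuprate methylation.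
3. Key disconnection: the C3–C9 bond of 14 ⇐ hydroxy mesylate 12, by a 1,2-shift of C3 from C8 to C9 (ring A six to five, ring B six to seven, in one event).
4. 12 ⇐ (S)-Wieland–Miescher ketone 1: C4 reduction, C1 oxygen by α'-hydroxylation and inversion, isopropyl addition to C10 anti to the C1 oxygen, acetonide, α-face dihydroxylation of C8=C9, C9 mesylation.
5. Ring order: both six-membered rings come with 1; the five- and seven-membered rings form together in step 10.

Key step: step 10

Assumption: 1 and 22 are purchased; the C6 methyl, which ends on an sp2 carbon, is introduced after the ring expansion so that no uncontrolled C6 stereocentre is carried through the decalin stage.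
Conventions: the numbering C1–C10 above is used for every intermediate; β is the face of the C3 methyl, α the opposite face; reagents whose atoms do not reach the target are not numbered.

**Route**

Step 1
Reactants: 1 (S)-Wieland–Miescher ketone
Product: 2 (4aS,5S)-5-hydroxy-4a-methyl-4,4a,5,6,7,8-hexahydronaphthalen-2(3H)-one (C4β-alcohol, C8=C9–C10=O enone)
Conditions: NaBH4 (0.3 equiv), EtOH, −10 → 0 °C
Reagents that add atoms: none
Why: Chemoselective NaBH4 reduction of the saturated C4 ketone (the conjugated C10 ketone is less electrophilic), with hydride delivered anti to the angular methyl, should give the equatorial C4β alcohol.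

Step 2
Reactants: 2 C4β-hydroxy enone
Product: 3 C4β-OTBS enone
Conditions: TBSCl, imidazole, DMF, rt
Reagents that add atoms: tert-butyldimethylsilyl chloride, CC(C)(C)[Si](C)(C)Cl
Why: Standard silylation of a secondary alcohol protects C4–OH through to the last step.

Step 3
Reactants: 3 C4β-OTBS enone
Product: 5 C1α-hydroxy enone (OH trans to the C3 methyl), via lithium dienolate 4 (not isolated)
Conditions: LiN(iPr)2, THF, −78 °C; 2-(phenylsulfonyl)-3-phenyloxaziridine, −78 °C; aq. NH4Cl
Reagents that add atoms: 2-(phenylsulfonyl)-3-phenyloxaziridine, O=S(=O)(c1ccccc1)N1OC1c1ccccc1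
Why: Kinetic α'-deprotonation at C1 gives the cross-conjugated dienolate, and enolate hydroxylation by the N-sulfonyloxaziridine should occur anti to the angular methyl to give the equatorial C1α alcohol, which is also the thermodynamic epimer.

Step 4
Reactants: 5 C1α-hydroxy enone
Product: 6 C1β-benzoyloxy enone (benzoate cis to the C3 methyl)
Conditions: PhCO2H, PPh3, DIAD, toluene, 0 °C → rt
Reagents that add atoms: benzoic acid, OC(=O)c1ccccc1
Why: Mitsunobu esterification inverts C1 by SN2 displacement of the carbonyl-activated alkoxyphosphonium under neutral conditions that should not epimerise the α-ketol ester.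

Step 5
Reactants: 6 C1β-benzoyloxy enone; 7 isopropylmagnesium chloride
Product: 8 tertiary allylic alcohol (C10β-OH, C10α-isopropyl, C1β-OBz, C8=C9, C4β-OTBS)
Conditions: anhydrous CeCl3, iPrMgCl, THF, −78 °C; aq. NH4Cl
Reagents that add atoms: isopropylmagnesium chloride, CC(C)[Mg]Cl
Why: The organocerium reagent (1,2-selective, weakly basic) should add to the C10 ketone faster than to the ester and without enolisation or hydride transfer, entering on the α face anti to the neighbouring C1–O bond (polar 1,2-induction), which sets C10–OH β and cis to the C1 oxygen.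

Step 6
Reactants: 8 tertiary allylic alcohol benzoate
Product: 9 C1β,C10β-diol (C10α-isopropyl, C8=C9, C4β-OTBS)
Conditions: K2CO3, MeOH, rt
Reagents that add atoms: none
Why: Base-catalysed methanolysis removes the benzoate, wherever it sits after a possible 1,2-acyl shift, and leaves the cis-diol.

Step 7
Reactants: 9 C1β,C10β-diol
Product: 10 C1β,C10β-O-isopropylidene octalin (C8=C9, C10α-isopropyl, C4β-OTBS)
Conditions: 2-methoxypropene, PPTS (cat.), CH2Cl2, 0 °C
Reagents that add atoms: 2-methoxypropene, COC(C)=C
Why: Ketalisation of the cis-1,2-diol with the enol ether needs only a trace of weak acid, which should spare the ionisable tertiary allylic C10 alcohol.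

Step 8
Reactants: 10 acetonide octalin
Product: 11 trans-decalin C8α,C9α-diol (C1β,C10β-acetonide, C4β-OTBS)
Conditions: OsO4 (0.1 equiv), N-methylmorpholine N-oxide, pyridine, acetone/tBuOH/H2O, 40 °C
Reagents that add atoms: osmium tetroxide, O=[Os](=O)(=O)=O; N-methylmorpholine N-oxide, C[N+]1([O-])CCOCC1; water, O
Why: Catalytic OsO4 syn-dihydroxylation should take place on the α face, anti to both the angular C3 methyl and the pseudoaxial allylic C10–O bond, giving the trans-decalin with C8–OH axial and C9–OH equatorial.

Step 9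
Reactants: 11 C8α,C9α-diol
Product: 12 C9α-mesylate with free C8α-OH (C1β,C10β-acetonide, C4β-OTBS)
Conditions: MsCl, Et3N, CH2Cl2, −10 °C
Reagents that add atoms: methanesulfonyl chloride, CS(=O)(=O)Cl
Why: Sulfonylation via sulfene reaches the equatorial secondary C9 hydroxyl while the tertiary C8 hydroxyl does not react, and the cis relationship excludes epoxide closure.

Step 10
Reactants: 12 C9α-mesylate
Product: 14 cis-fused hydroazulen-8-one (C1β,C10β-acetonide; C10α-isopropyl; C3β-methyl; C9β-H; C4β-OTBS), via potassium C8-alkoxide 13 (not isolated)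
Conditions: KOtBu (1.2 equiv), tBuOH/THF, 0 °C → rt; prompt aq. NH4Cl quench
Reagents that add atoms: none
Why: KOtBu deprotonates the tertiary C8 hydroxyl and the alkoxide pushes C3 from C8 to C9 in a concerted 1,2-shift as the C9 mesylate leaves, so that C3–C9 forms and C8 becomes the ketone without a free cation. The closest known reaction type is the base-induced pinacol-type (semipinacol) rearrangement of decalin cis-diol monosulfonates to hydroazulenones. The cyclopentane (C1, C2, C3, C9, C10) arises by contraction of ring A and the cycloheptanone (C3 to C9) by expansion of ring B through this single migration, not by an end-to-end cyclisation. The only new stereocentre is C9: C3 enters anti to the departing mesylate (inversion at C9) and migrates with retention, which places C9–H cis to the angular methyl. The step needs migration of the C3–C8 bond over every alternative, and this is secured because the α-oriented C9–O bond is antiperiplanar to C8–C3 in the chair and still close to it in a twist form of ring A, C9 has no β-hydrogen for elimination, and the acetonide keeps the C10 oxygen from acting as a second donor. The quench as soon as 12 is consumed is meant to prevent epimerisation of the new ketone at C9.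

Step 11
Reactants: 14 hydroazulen-8-one
Product: 16 C7=C8 trimethylsilyl enol ether, via lithium C7-enolate 15 (not isolated)
Conditions: LiN(iPr)2, THF, −78 °C; Me3SiCl, Et3N, −78 → 0 °C
Reagents that add atoms: chlorotrimethylsilane, C[Si](C)(C)Cl
Why: Kinetic enolisation should take the C7 methylene hydrogen and not the C9 methine, which is flanked by two quaternary carbons, so C9 is not touched before O-silylation.

Step 12
Reactants: 16 C7=C8 silyl enol ether
Product: 17 C6=C7 en-8-one (C1β,C10β-acetonide, C4β-OTBS)
Conditions: Pd(OAc)2 (1.1 equiv), MeCN, rt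
Reagents that add atoms: none
Why: Saegusa–Ito dehydrogenation: the divalent palladium enolate at C7 undergoes β-hydride elimination from C6, the only position that can give an enone because C3 and C10 carry no hydrogen.

Step 13
Reactants: 17 C6=C7 en-8-one; 18 methyllithium
Product: 19 6-methyl C7=C8 trimethylsilyl enol ether (C6 epimers not distinguished; the centre is erased in step 14)
Conditions: CuI, MeLi (Me2CuLi formed in the flask), Me3SiCl, THF, −78 °C; Et3N, aq. NaHCO3
Reagents that add atoms: methyllithium, C[Li]; chlorotrimethylsilane, C[Si](C)(C)Cl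
Why: Silyl-chloride-accelerated conjugate addition of lithium dimethylcuprate places the methyl on C6 and traps the enolate regiospecifically as the C7=C8 silyl enol ether.

Step 14
Reactants: 19 6-methyl silyl enol ether
Product: 20 6-methyl-6-en-8-one (C1β,C10β-acetonide, C4β-OTBS)
Conditions: Pd(OAc)2 (1.1 equiv), MeCN, 40 °C
Reagents that add atoms: none
Why: A second Saegusa–Ito dehydrogenation removes the C6 hydrogen and gives the β-methyl enone from either C6 epimer.

Step 15
Reactants: 20 6-methyl-6-en-8-one
Product: 21 C8α allylic alcohol (C8–H β, cis to C9–H)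
Conditions: NaBH4, CeCl3·7H2O, MeOH, −40 °C
Reagents that add atoms: none
Why: Luche 1,2-reduction should deliver hydride to the convex β face of the cis-fused bicycle (the face of C9–H, away from the cyclopentane and its α-isopropyl), giving the C8α alcohol.

Step 16
Reactants: 21 C8α allylic alcohol; 22 4-(tert-butyldimethylsilyloxy)benzoic acid
Product: 23 C8α 4-(tert-butyldimethylsilyloxy)benzoate
Conditions: DCC, DMAP (cat.), CH2Cl2, 0 °C → rt
Reagents that add atoms: 4-(tert-butyldimethylsilyloxy)benzoic acid, CC(C)(C)[Si](C)(C)Oc1ccc(cc1)C(O)=O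
Why: Steglich esterification acylates the only free hydroxyl with retention at C8.

Step 17
Reactants: 23 C8 ester acetonide
Product: 24 C1β,C10β-diol (C8 ester and both silyl ethers retained)
Conditions: PPTS, MeOH, 40 °C
Reagents that add atoms: none
Why: Mild acid-catalysed transketalisation to methanol should remove the acetonide while the hindered secondary and the aryl silyl ethers and the allylic ester survive.

Step 18
Reactants: 24 C1β,C10β-diol; 25 acetic anhydride
Product: 26 C1β-acetate (C10–OH free)
Conditions: Ac2O, pyridine, DMAP (cat.), CH2Cl2, 0 °C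
Reagents that add atoms: acetic anhydride, CC(=O)OC(C)=O
Why: DMAP-catalysed acetylation takes the secondary C1 hydroxyl; the tertiary C10 hydroxyl does not react under these conditions.

Step 19
Reactants: 26 C1β-acetate bis-silyl ether
Product: 27 target
Conditions: HF·pyridine, pyridine/THF, 0 °C → rt
Reagents that add atoms: none
Why: Buffered fluoride desilylation cleaves the aryl and the C4 silyl ethers without acyl migration or ionisation of the allylic ester.

**Compound list**

1 | (S)-Wieland–Miescher ketone, (S)-8a-methyl-3,4,8,8a-tetrahydronaphthalene-1,6(2H,7H)-dione | C[C@]12CCC(=O)C=C1CCCC2=O | starting material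
2 | (4aS,5S)-5-hydroxy-4a-methyl-4,4a,5,6,7,8-hexahydronaphthalen-2(3H)-one (C4β-OH) | C[C@]12CCC(=O)C=C1CCC[C@@H]2O | intermediate
3 | C4β-OTBS enone | C[C@]12CCC(=O)C=C1CCC[C@@H]2O[Si](C)(C)C(C)(C)C | intermediate
4 | lithium C1=C10 dienolate of 3 | [Li+].C[C@]12CC=C([O-])C=C1CCC[C@@H]2O[Si](C)(C)C(C)(C)C | intermediate (not isolated)
5 | C1α-hydroxy enone (OH trans to C3 methyl) | C[C@]12C[C@@H](O)C(=O)C=C1CCC[C@@H]2O[Si](C)(C)C(C)(C)C | intermediate
6 | C1β-benzoyloxy enone | C[C@]12C[C@H](OC(=O)c3ccccc3)C(=O)C=C1CCC[C@@H]2O[Si](C)(C)C(C)(C)C | intermediate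
7 | isopropylmagnesium chloride | CC(C)[Mg]Cl | starting material
8 | C10β-hydroxy-C10α-isopropyl C1β-benzoate, C8=C9 | C[C@]12C[C@H](OC(=O)c3ccccc3)[C@@](O)(C(C)C)C=C1CCC[C@@H]2O[Si](C)(C)C(C)(C)C | intermediate
9 | C1β,C10β-diol, C10α-isopropyl, C8=C9 | C[C@]12C[C@H](O)[C@@](O)(C(C)C)C=C1CCC[C@@H]2O[Si](C)(C)C(C)(C)C | intermediate
10 | C1β,C10β-O-isopropylidene octalin, C8=C9 | CC(C)[C@]12OC(C)(C)O[C@H]1C[C@]3(C)[C@@H](O[Si](C)(C)C(C)(C)C)CCCC3=C2 | intermediate
11 | trans-decalin C8α,C9α-diol, C1β,C10β-acetonide | CC(C)[C@]12OC(C)(C)O[C@H]1C[C@]3(C)[C@@H](O[Si](C)(C)C(C)(C)C)CCC[C@@]3(O)[C@@H]2O | intermediate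
12 | C9α-mesylate, C8α-OH (key-step precursor) | CC(C)[C@]12OC(C)(C)O[C@H]1C[C@]3(C)[C@@H](O[Si](C)(C)C(C)(C)C)CCC[C@@]3(O)[C@@H]2OS(C)(=O)=O | intermediate
13 | potassium C8-alkoxide of 12 | [K+].CC(C)[C@]12OC(C)(C)O[C@H]1C[C@]3(C)[C@@H](O[Si](C)(C)C(C)(C)C)CCC[C@@]3([O-])[C@@H]2OS(C)(=O)=O | intermediate (not isolated)
14 | cis-fused hydroazulen-8-one, C1β,C10β-acetonide, C4β-OTBS | CC(C)[C@]12OC(C)(C)O[C@H]1C[C@]3(C)[C@@H](O[Si](C)(C)C(C)(C)C)CCCC(=O)[C@H]23 | intermediate
15 | lithium C7=C8 enolate of 14 | [Li+].CC(C)[C@]12OC(C)(C)O[C@H]1C[C@]3(C)[C@@H](O[Si](C)(C)C(C)(C)C)CCC=C([O-])[C@H]23 | intermediate (not isolated)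
16 | C7=C8 trimethylsilyl enol ether | CC(C)[C@]12OC(C)(C)O[C@H]1C[C@]3(C)[C@@H](O[Si](C)(C)C(C)(C)C)CCC=C(O[Si](C)(C)C)[C@H]23 | intermediate
17 | C6=C7 en-8-one | CC(C)[C@]12OC(C)(C)O[C@H]1C[C@]3(C)[C@@H](O[Si](C)(C)C(C)(C)C)CC=CC(=O)[C@H]23 | intermediate
18 | methyllithium | C[Li] | starting material
19 | 6-methyl C7=C8 trimethylsilyl enol ether (C6 epimers) | CC(C)[C@]12OC(C)(C)O[C@H]1C[C@]3(C)[C@@H](O[Si](C)(C)C(C)(C)C)CC(C)C=C(O[Si](C)(C)C)[C@H]23 | intermediate
20 | 6-methyl-6-en-8-one | CC(C)[C@]12OC(C)(C)O[C@H]1C[C@]3(C)[C@@H](O[Si](C)(C)C(C)(C)C)CC(C)=CC(=O)[C@H]23 | intermediate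
21 | C8α allylic alcohol | CC(C)[C@]12OC(C)(C)O[C@H]1C[C@]3(C)[C@@H](O[Si](C)(C)C(C)(C)C)CC(C)=C[C@H](O)[C@H]23 | intermediate
22 | 4-(tert-butyldimethylsilyloxy)benzoic acid | CC(C)(C)[Si](C)(C)Oc1ccc(cc1)C(O)=O | starting material
23 | C8α 4-(tert-butyldimethylsilyloxy)benzoate, acetonide | CC(C)[C@]12OC(C)(C)O[C@H]1C[C@]3(C)[C@@H](O[Si](C)(C)C(C)(C)C)CC(C)=C[C@H](OC(=O)c4ccc(O[Si](C)(C)C(C)(C)C)cc4)[C@H]23 | intermediate
24 | C1β,C10β-diol, C8 ester, bis-silyl ether | O[C@H]1C[C@]2(C)[C@@H](O[Si](C)(C)C(C)(C)C)CC(C)=C[C@H](OC(=O)c3ccc(O[Si](C)(C)C(C)(C)C)cc3)[C@@H]2[C@]1(O)C(C)C | intermediate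
25 | acetic anhydride | CC(=O)OC(C)=O | starting material
26 | C1β-acetate, bis-silyl ether | CC(=O)O[C@H]1C[C@]2(C)[C@@H](O[Si](C)(C)C(C)(C)C)CC(C)=C[C@H](OC(=O)c3ccc(O[Si](C)(C)C(C)(C)C)cc3)[C@@H]2[C@]1(O)C(C)C | intermediate
27 | CNP0146780.2 | CC(=O)O[C@H]1C[C@]2(C)[C@@H](O)CC(C)=C[C@H](OC(=O)c3ccc(O)cc3)[C@@H]2[C@]1(O)C(C)C | target

**Totals and risks**

Total step count: 19. Longest linear sequence: 19 steps (1 to 27).

Steps most likely to fail:

Step 8. The C8=C9 alkene is trisubstituted and flanked by the quaternary C3 and the fully substituted C10, so osmate ester formation may be too slow for catalytic turnover, and attack on the β face may compete and erode the facial selectivity. The fallback sets out from 10 and returns at 11. Buffered peracid epoxidation (mCPBA, NaHCO3, CH2Cl2), which is sterically less demanding, should give the 8α,9α-epoxide F1. Diethylaluminium 2,2,6,6-tetramethylpiperidide, Et2Al(NC9H18), in toluene then removes a C7 hydrogen (the only hydrogen next to the epoxide) with opening of the C8–O bond, to give the C7=C8 allylic alcohol with retained C9α-OH F2. VO(acac)2/tBuOOH epoxidises C7=C8 syn to that hydroxyl to give the 7α,8α-epoxy alcohol F3. LiAlH4 in THF opens it trans-diaxially at the less substituted C7 and gives 11.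

Step 10. After the shift, the alkoxide base may enolise the new ketone towards C9 and equilibrate the kinetically formed cis-fused ketone to its trans-fused epimer; if ring A twists far out of the aligned conformation, the shift may also become slow enough for decomposition to compete. The fallback sets out from 12 and returns at 14, and replaces anionic push by electrophilic pull. Et3Al in CH2Cl2 at −78 °C turns the C8 hydroxyl into an aluminium alkoxide, and the Lewis-acidic aluminium assists departure of the mesylate. The same C3 shift then runs without free base (organoaluminium-promoted pinacol-type rearrangement of a β-mesyloxy alcohol), so the C9 hydrogen is not exchanged. No new compound is made (F0).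

Step 4. The displacement at C1 must occur on the face of the angular methyl, so the alkoxyphosphonium may eliminate towards the diosphenol or be acylated with retention, leaving the C1α configuration. The fallback sets out from 5 and returns at 9. Silylation (Et3SiCl, imidazole, DMF) gives the C1α-triethylsilyloxy enone F4. Enolisation at C1 with LiN(iPr)2 at −78 °C and kinetic protonation on the open α face with a hindered phenol (2,6-di-tert-butyl-4-methylphenol) should give the contra-thermodynamic C1β-triethylsilyloxy enone F5. iPrMgCl/CeCl3 adds anti to the C1–O bond to give the C10 tertiary alcohol F6. Selective cleavage of the triethylsilyl ether (HF·pyridine, pyridine/THF, 0 °C, with the hindered C4 TBS ether retained) gives 9.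

**Further compounds**

F1 | step 8 | 8α,9α-epoxide of 10 | CC(C)[C@]12OC(C)(C)O[C@H]1C[C@]3(C)[C@@H](O[Si](C)(C)C(C)(C)C)CCC[C@@]3(O4)[C@@H]24
F2 | step 8 | C7=C8 allylic alcohol, C9α-OH | CC(C)[C@]12OC(C)(C)O[C@H]1C[C@]3(C)[C@@H](O[Si](C)(C)C(C)(C)C)CCC=C3[C@@H]2O
F3 | step 8 | 7α,8α-epoxy C9α-alcohol | CC(C)[C@]12OC(C)(C)O[C@H]1C[C@]3(C)[C@@H](O[Si](C)(C)C(C)(C)C)CC[C@@H]4O[C@]34[C@@H]2O
F0 | step 10 | none | none
F4 | step 4 | C1α-triethylsilyloxy enone | C[C@]12C[C@@H](O[Si](CC)(CC)CC)C(=O)C=C1CCC[C@@H]2O[Si](C)(C)C(C)(C)C
F5 | step 4 | C1β-triethylsilyloxy enone | C[C@]12C[C@H](O[Si](CC)(CC)CC)C(=O)C=C1CCC[C@@H]2O[Si](C)(C)C(C)(C)C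
F6 | step 4 | C10β-hydroxy-C10α-isopropyl C1β-triethylsilyl ether | C[C@]12C[C@H](O[Si](CC)(CC)CC)[C@@](O)(C(C)C)C=C1CCC[C@@H]2O[Si](C)(C)C(C)(C)C
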